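**Retrosynthetic overview**
1. Target 20 ← tri-O-methyl dialdehyde 19 ← aryl cyclopentanone 18: the diformylphloroglucinol is unveiled last (twofold Rieche formylation, then O-demethylation).
2. 18 ← acyclic allyl vinyl ether 16 in one flask: a Claisen rearrangement joins the future quaternary ring carbon to the future ring CH and releases an aldehyde; rhodium-catalysed hydroacylation then adds its C–H bond across the new vinyl group and closes the cyclopentanone at its C(=O)–CH2 bond.
3. Enabling feature: in the cyclopentanone the carbonyl carbon has on one side the CH2–CH2 edge ending at the all-carbon quaternary ring carbon and on the other the ring CH carrying the cyclopropane. This 2,3,3-trisubstituted ketone is the retron of a 3-vinyl aldehyde (vinyl on a quaternary carbon, so it cannot isomerise), which is itself a Claisen retron.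
4. 16 ← (E)-alkenyl iodide 4 (cis-cyclopropane and oxobutyl chain from (+)-2-carene by ozonolysis and Takai olefination) + (E)-allylic alcohol 15 (benzylic stereocentre by Evans alkylation, then alkyne and carboalumination), joined by copper-catalysed C–O coupling.
5. Ring order: the cyclopropane (chiral pool) and the benzene ring (purchased) are carried in; the cyclopentanone is the only ring formed, in step 11.

Key step: step 11

Remark: locants used below are C1 (ring C=O), C2 and C3 (ring CH2), C4 (quaternary ring carbon with CH3), C5 (ring CH), C6 and C7 (cyclopropane CH; C7 carries the oxobutyl chain), C11 (C(CH3)2) and C9′ (benzylic CH); (+)-2-carene is taken as the (1S,6R) enantiomer and 5 and 6 as catalogue chemicals.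

**Route**

Step 1
Reactants: 1 (+)-2-carene, (1S,6R)-3,7,7-trimethylbicyclo[4.1.0]hept-2-ene
Product: 3 (1S,3R)-2,2-dimethyl-3-(3-oxobutyl)cyclopropane-1-carbaldehyde (cis), via ozonide 2 (not isolated)
Conditions: O3, CH2Cl2, −78 °C; then Me2S, −78 °C → rt
Reagents that add atoms: ozone, `O=[O+][O-]`
Why: Ozonolysis with reductive work-up cleaves the only C=C bond of 1 into ketone and aldehyde without touching the cyclopropane, so both cyclopropane stereocentres and their cis relationship come unchanged from the chiral pool.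

Step 2
Reactants: 3 (1S,3R)-2,2-dimethyl-3-(3-oxobutyl)cyclopropane-1-carbaldehyde
Product: 4 4-[(1R,3R)-3-[(E)-2-iodoethenyl]-2,2-dimethylcyclopropyl]butan-2-one
Conditions: CrCl2 (6 equiv), CHI3 (2 equiv), THF/1,4-dioxane, 0 °C → rt
Reagents that add atoms: iodoform, `IC(I)I`
Why: Takai olefination, in which the geminal dichromium reagent from CHI3 adds to the aldehyde far faster than to the methyl ketone and eliminates to the (E)-iodoalkene under non-basic conditions that should leave the cis-cyclopropane unepimerised; no new stereocentre.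

Step 3
Reactants: 5 2-(2,4,6-trimethoxyphenyl)acetic acid; 6 (4S)-4-benzyl-1,3-oxazolidin-2-one
Product: 8 (4S)-4-benzyl-3-[2-(2,4,6-trimethoxyphenyl)acetyl]-1,3-oxazolidin-2-one, via mixed anhydride 7 (not isolated)
Conditions: t-BuCOCl, Et3N, THF, −20 °C; then 6, LiCl, −20 °C → rt
Reagents that add atoms: none
Why: N-acylation of the oxazolidinone through the mixed pivalic anhydride, which is attacked at its less hindered arylacetyl carbonyl, is the standard entry to the auxiliary-bound substrate; no stereocentre is formed.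

Step 4
Reactants: 8 (4S)-4-benzyl-3-[2-(2,4,6-trimethoxyphenyl)acetyl]-1,3-oxazolidin-2-one
Product: 9 (4S)-4-benzyl-3-[(2S)-4-methyl-2-(2,4,6-trimethoxyphenyl)pent-4-enoyl]-1,3-oxazolidin-2-one
Conditions: NaN(SiMe3)2, THF, −78 °C; then CH2=C(CH3)CH2Br, −78 → −40 °C
Reagents that add atoms: 3-bromo-2-methylprop-1-ene, `CC(=C)CBr`
Why: Evans auxiliary alkylation, in which the chelated (Z)-sodium enolate is alkylated by the reactive allylic bromide on the face away from the benzyl group, setting the benzylic stereocentre (2S here, the later 1R benzylic centre C9′ of the target).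

Step 5
Reactants: 9 (4S)-4-benzyl-3-[(2S)-4-methyl-2-(2,4,6-trimethoxyphenyl)pent-4-enoyl]-1,3-oxazolidin-2-one
Product: 10 (4S)-4-benzyl-3-[(2S)-4-methyl-2-(2,4,6-trimethoxyphenyl)pentanoyl]-1,3-oxazolidin-2-one
Conditions: H2 (1 atm), Pd/C (10%), EtOAc, rt
Reagents that add atoms: none
Why: Heterogeneous catalytic hydrogenation saturates the 1,1-disubstituted alkene to the isobutyl group, while the stereocentre, the imide and the carbon-bound benzyl group are not affected.

Step 6
Reactants: 10 (4S)-4-benzyl-3-[(2S)-4-methyl-2-(2,4,6-trimethoxyphenyl)pentanoyl]-1,3-oxazolidin-2-one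
Product: 11 (2S)-4-methyl-2-(2,4,6-trimethoxyphenyl)pentan-1-ol
Conditions: LiBH4, H2O (1 equiv), Et2O, 0 °C
Reagents that add atoms: none
Why: Reductive removal of the auxiliary with LiBH4 attacks the exocyclic imide carbonyl and gives the primary alcohol without enolisation, so the stereocentre is kept and the auxiliary is recovered.

Step 7
Reactants: 11 (2S)-4-methyl-2-(2,4,6-trimethoxyphenyl)pentan-1-ol
Product: 12 (2S)-4-methyl-2-(2,4,6-trimethoxyphenyl)pentanal
Conditions: Dess–Martin periodinane, CH2Cl2, 0 °C → rt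
Reagents that add atoms: none
Why: Dess–Martin oxidation under neutral conditions gives the α-aryl aldehyde, which is used at once to avoid enolisation of the benzylic stereocentre.

Step 8
Reactants: 12 (2S)-4-methyl-2-(2,4,6-trimethoxyphenyl)pentanal
Product: 13 1,3,5-trimethoxy-2-[(3R)-5-methylhex-1-yn-3-yl]benzene
Conditions: Me3SiCHN2, n-BuLi, THF, −78 °C; then 12, −78 → 0 °C
Reagents that add atoms: trimethylsilyldiazomethane, `C[Si](C)(C)C=[N+]=[N-]`
Why: Colvin rearrangement (one-carbon homologation of an aldehyde to a terminal alkyne through addition, Peterson elimination, loss of N2 and 1,2-hydrogen shift of the alkylidene carbene) runs at −78 °C, where addition should outpace enolisation, so the benzylic centre is retained.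

Step 9
Reactants: 13 1,3,5-trimethoxy-2-[(3R)-5-methylhex-1-yn-3-yl]benzene
Product: 15 (2E,4R)-3,6-dimethyl-4-(2,4,6-trimethoxyphenyl)hept-2-en-1-ol, via alkenylalane 14 (not isolated)
Conditions: Me3Al, Cp2ZrCl2 (25 mol%), CH2Cl2, 0 °C → rt; then n-BuLi, (CH2O)n, THF, −78 °C → rt
Reagents that add atoms: trimethylaluminium, `C[Al](C)C`; formaldehyde (from paraformaldehyde), `C=O`
Why: Negishi zirconium-catalysed carboalumination adds CH3–Al syn across the terminal alkyne with methyl at the internal carbon, and the derived aluminate is hydroxymethylated with retention, which fixes the (E)-trisubstituted alkene geometry needed for the sigmatropic step; no new stereocentre.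

Step 10
Reactants: 15 (2E,4R)-3,6-dimethyl-4-(2,4,6-trimethoxyphenyl)hept-2-en-1-ol; 4 4-[(1R,3R)-3-[(E)-2-iodoethenyl]-2,2-dimethylcyclopropyl]butan-2-one
Product: 16 4-[(1R,3R)-3-[(E)-2-{[(2E,4R)-3,6-dimethyl-4-(2,4,6-trimethoxyphenyl)hept-2-en-1-yl]oxy}ethenyl]-2,2-dimethylcyclopropyl]butan-2-one
Conditions: CuI (10 mol%), 3,4,7,8-tetramethyl-1,10-phenanthroline (20 mol%), Cs2CO3, toluene, 80 °C
Reagents that add atoms: none
Why: Ullmann-type copper-catalysed C–O coupling of a primary allylic alcohol with an (E)-alkenyl iodide proceeds with retention of alkene geometry and, at 80 °C, below the temperature of the [3,3] shift, so the (E,E)-allyl vinyl ether should be isolable.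

Step 11
Reactants: 16 4-[(1R,3R)-3-[(E)-2-{[(2E,4R)-3,6-dimethyl-4-(2,4,6-trimethoxyphenyl)hept-2-en-1-yl]oxy}ethenyl]-2,2-dimethylcyclopropyl]butan-2-one
Product: 18 (2R,3R)-2-[(1R,3R)-2,2-dimethyl-3-(3-oxobutyl)cyclopropyl]-3-methyl-3-[(1R)-3-methyl-1-(2,4,6-trimethoxyphenyl)butyl]cyclopentan-1-one, via pentenal 17 (not isolated)
Conditions: ClCH2CH2Cl (degassed, sealed tube), 130 °C; then 25 °C, [Rh(nbd)(dppe)]BF4 (10 mol%, activated with H2), 25 → 50 °C
Reagents that add atoms: none
Why: On heating, 16 undergoes a Claisen [3,3]-sigmatropic rearrangement through a chair transition state that forms the C4–C5 bond and releases the 4-pentenal 17; the cationic monovalent rhodium catalyst then adds oxidatively to the aldehyde C–H bond, the hydride is delivered to the internal vinyl carbon C3 to give a six-membered acyl–alkyl rhodacycle, and reductive elimination forms the C1–C2 bond. The closest known reaction types are the tandem Claisen rearrangement/hydroacylation of allyl vinyl ethers to cyclopentanones and the rhodium–diphosphine cyclisation of 4-pentenals. The cyclopentanone is the only ring closed, by metal-templated anti-Markovnikov hydroacylation of the vinyl group (formally a 5-endo addition of the acyl C–H bond, the four-membered alternative being strained and reversible). The quaternary centre C4 is controlled by the benzylic stereocentre C9′: in the chair the trimethoxyphenyl group lies anti to the forming bond, the C9′–H next to the geminal methyl group (A(1,2) strain) and the isobutyl group next to the vinylic hydrogen, so that the enol carbon should add to the face giving 4R, and the cyclopropane should reinforce this because the required enol face places its compact C(CH3)2 carbon, not the carbon carrying the oxobutyl chain, beside the forming bond. C5 follows from the (E)-enol ether and (E)-allyl geometries, which put the cyclopropyl group and C9′ both equatorial in the chair (cyclopropyl cis to CH3 and trans to C9′ in the ring), the arrangement that is also expected to be favoured thermodynamically at this ketone-epimerisable centre. The step needs π-facial selectivity in the sigmatropic stage and, in the rhodium stage, ring closure faster than decarbonylation without alkene migration; the first is secured by the bulky di-ortho-substituted aryl group on C9′, the second by the gem-dialkyl effect of the 2,3,3-trisubstituted pentenal and by the vinyl group standing on the quaternary carbon C4, which has no allylic hydrogen.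

Step 12
Reactants: 18 (2R,3R)-2-[(1R,3R)-2,2-dimethyl-3-(3-oxobutyl)cyclopropyl]-3-methyl-3-[(1R)-3-methyl-1-(2,4,6-trimethoxyphenyl)butyl]cyclopentan-1-one
Product: 19 5-[(1R)-1-{(1R,2R)-2-[(1R,3R)-2,2-dimethyl-3-(3-oxobutyl)cyclopropyl]-1-methyl-3-oxocyclopentyl}-3-methylbutyl]-2,4,6-trimethoxybenzene-1,3-dicarbaldehyde
Conditions: Cl2CHOCH3 (excess), TiCl4, CH2Cl2, −78 → 0 °C; then H2O
Reagents that add atoms: dichloromethyl methyl ether, `COC(Cl)Cl`; water, `O`
Why: Rieche formylation, in which the TiCl4-activated dichloromethyl methyl ether attacks the only two free aryl positions, each activated by two flanking methoxy groups, and aqueous work-up unveils both aldehydes; no stereocentre is involved.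

Step 13
Reactants: 19 5-[(1R)-1-{(1R,2R)-2-[(1R,3R)-2,2-dimethyl-3-(3-oxobutyl)cyclopropyl]-1-methyl-3-oxocyclopentyl}-3-methylbutyl]-2,4,6-trimethoxybenzene-1,3-dicarbaldehyde
Product: 20 5-[(1R)-1-{(1R,2R)-2-[(1R,3R)-2,2-dimethyl-3-(3-oxobutyl)cyclopropyl]-1-methyl-3-oxocyclopentyl}-3-methylbutyl]-2,4,6-trihydroxybenzene-1,3-dicarbaldehyde (CNP0217082.3)
Conditions: BBr3 (8 equiv), CH2Cl2, −78 → 0 °C; then H2O, 0 °C
Reagents that add atoms: none
Why: BBr3-mediated aryl methyl ether cleavage, accelerated by chelation of boron between each methoxy oxygen and a neighbouring formyl group, frees the three phenols under cold, aprotic conditions that should spare the cyclopropane, the two ketones and all stereocentres.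

**Compound list**

1 | (+)-2-carene, (1S,6R)-3,7,7-trimethylbicyclo[4.1.0]hept-2-ene | `CC1=C[C@H]2[C@@H](CC1)C2(C)C` | starting material
2 | secondary ozonide of 1 (1,2,4-trioxolane across the former C=C bond; acetal centres undefined) | `CC12CC[C@@H]3[C@H](C(OO1)O2)C3(C)C` | intermediate (not isolated)
3 | (1S,3R)-2,2-dimethyl-3-(3-oxobutyl)cyclopropane-1-carbaldehyde | `CC(=O)CC[C@@H]1[C@H](C=O)C1(C)C` | intermediate
4 | 4-[(1R,3R)-3-[(E)-2-iodoethenyl]-2,2-dimethylcyclopropyl]butan-2-one | `CC(=O)CC[C@@H]1[C@H](/C=C/I)C1(C)C` | intermediate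
5 | 2-(2,4,6-trimethoxyphenyl)acetic acid | `COc1cc(OC)c(CC(=O)O)c(OC)c1` | starting material
6 | (4S)-4-benzyl-1,3-oxazolidin-2-one | `O=C1N[C@@H](Cc2ccccc2)CO1` | starting material
7 | 2,2-dimethylpropanoic 2-(2,4,6-trimethoxyphenyl)acetic anhydride | `COc1cc(OC)c(CC(=O)OC(=O)C(C)(C)C)c(OC)c1` | intermediate (not isolated)
8 | (4S)-4-benzyl-3-[2-(2,4,6-trimethoxyphenyl)acetyl]-1,3-oxazolidin-2-one | `COc1cc(OC)c(CC(=O)N2[C@@H](Cc3ccccc3)COC2=O)c(OC)c1` | intermediate
9 | (4S)-4-benzyl-3-[(2S)-4-methyl-2-(2,4,6-trimethoxyphenyl)pent-4-enoyl]-1,3-oxazolidin-2-one | `C=C(C)C[C@@H](c1c(OC)cc(OC)cc1OC)C(=O)N1[C@@H](Cc2ccccc2)COC1=O` | intermediate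
10 | (4S)-4-benzyl-3-[(2S)-4-methyl-2-(2,4,6-trimethoxyphenyl)pentanoyl]-1,3-oxazolidin-2-one | `CC(C)C[C@@H](c1c(OC)cc(OC)cc1OC)C(=O)N1[C@@H](Cc2ccccc2)COC1=O` | intermediate
11 | (2S)-4-methyl-2-(2,4,6-trimethoxyphenyl)pentan-1-ol | `CC(C)C[C@@H](c1c(OC)cc(OC)cc1OC)CO` | intermediate
12 | (2S)-4-methyl-2-(2,4,6-trimethoxyphenyl)pentanal | `CC(C)C[C@@H](c1c(OC)cc(OC)cc1OC)C=O` | intermediate
13 | 1,3,5-trimethoxy-2-[(3R)-5-methylhex-1-yn-3-yl]benzene | `CC(C)C[C@@H](c1c(OC)cc(OC)cc1OC)C#C` | intermediate
14 | [(1E,3S)-2,5-dimethyl-3-(2,4,6-trimethoxyphenyl)hex-1-en-1-yl]dimethylalumane | `C[Al](C)/C=C(\C)[C@@H](CC(C)C)c1c(OC)cc(OC)cc1OC` | intermediate (not isolated)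
15 | (2E,4R)-3,6-dimethyl-4-(2,4,6-trimethoxyphenyl)hept-2-en-1-ol | `OC/C=C(\C)[C@@H](CC(C)C)c1c(OC)cc(OC)cc1OC` | intermediate
16 | 4-[(1R,3R)-3-[(E)-2-{[(2E,4R)-3,6-dimethyl-4-(2,4,6-trimethoxyphenyl)hept-2-en-1-yl]oxy}ethenyl]-2,2-dimethylcyclopropyl]butan-2-one | `CC(=O)CC[C@@H]1[C@H](/C=C/OC/C=C(\C)[C@@H](CC(C)C)c2c(OC)cc(OC)cc2OC)C1(C)C` | intermediate
17 | (2R,3R,4R)-2-[(1R,3R)-2,2-dimethyl-3-(3-oxobutyl)cyclopropyl]-3-ethenyl-3,6-dimethyl-4-(2,4,6-trimethoxyphenyl)heptanal | `CC(=O)CC[C@@H]1[C@H]([C@@H](C=O)[C@](C)(C=C)[C@@H](CC(C)C)c2c(OC)cc(OC)cc2OC)C1(C)C` | intermediate (not isolated)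
18 | (2R,3R)-2-[(1R,3R)-2,2-dimethyl-3-(3-oxobutyl)cyclopropyl]-3-methyl-3-[(1R)-3-methyl-1-(2,4,6-trimethoxyphenyl)butyl]cyclopentan-1-one | `CC(=O)CC[C@@H]1[C@H]([C@H]2C(=O)CC[C@]2(C)[C@@H](CC(C)C)c2c(OC)cc(OC)cc2OC)C1(C)C` | intermediate
19 | 5-[(1R)-1-{(1R,2R)-2-[(1R,3R)-2,2-dimethyl-3-(3-oxobutyl)cyclopropyl]-1-methyl-3-oxocyclopentyl}-3-methylbutyl]-2,4,6-trimethoxybenzene-1,3-dicarbaldehyde | `CC(=O)CC[C@@H]1[C@H]([C@H]2C(=O)CC[C@]2(C)[C@@H](CC(C)C)c2c(OC)c(C=O)c(OC)c(C=O)c2OC)C1(C)C` | intermediate
20 | 5-[(1R)-1-{(1R,2R)-2-[(1R,3R)-2,2-dimethyl-3-(3-oxobutyl)cyclopropyl]-1-methyl-3-oxocyclopentyl}-3-methylbutyl]-2,4,6-trihydroxybenzene-1,3-dicarbaldehyde (CNP0217082.3) | `CC(=O)CC[C@@H]1[C@H]([C@H]2C(=O)CC[C@]2(C)[C@@H](CC(C)C)c2c(O)c(C=O)c(O)c(C=O)c2O)C1(C)C` | target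

**Step count and risks**

Total step count: 13. Longest linear sequence: 11 steps (steps 3 to 13); steps 1 and 2 form the short branch that joins at step 10.

Steps most likely to fail:

Step 11. At 130 °C the facial discrimination exerted by the benzylic centre may be eroded, which would show as the C4-epimeric ring series. The cis-alkyl vinylcyclopropane of 16 may also be drained by a homodienyl 1,5-hydrogen shift before the [3,3] shift. The fallback is an ester-enolate rearrangement at or below 25 °C. Setting out from 16, the enol ether is oxidised with C5H5NH[CrO3Cl] to the allyl ester (2E,4R)-3,6-dimethyl-4-(2,4,6-trimethoxyphenyl)hept-2-en-1-yl 2-[(1S,3R)-2,2-dimethyl-3-(3-oxobutyl)cyclopropyl]acetate F1. LiN(i-Pr)2 and Me3SiCl in THF/DMPU (the methyl ketone travels as its silyl enol ether and is freed on acidic work-up) then trigger an Ireland–Claisen rearrangement through the same chair to the acid (2R,3R,4R)-2-[(1R,3R)-2,2-dimethyl-3-(3-oxobutyl)cyclopropyl]-3-ethenyl-3,6-dimethyl-4-(2,4,6-trimethoxyphenyl)heptanoic acid F2. LiAlH4 reduces acid and ketone to the diol (2R,3R,4R)-3-ethenyl-2-[(1R,3R)-3-(3-hydroxybutyl)-2,2-dimethylcyclopropyl]-3,6-dimethyl-4-(2,4,6-trimethoxyphenyl)heptan-1-ol F3. Dess–Martin oxidation of both carbinols rejoins the route at the pentenal 17, now isolated, which is cyclised with the same rhodium catalyst to 18.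

Step 13. Once boron chelates have formed with both formyl groups, cleavage of the last methyl ether may stall. The longer Lewis-acid exposure then needed invites condensation at the activated formyl groups and aldol-type reactions of the two ketones. The fallback reverses the order and formylates a free phenol. Setting out from 18, BBr3 (0 °C → rt) cleaves the three unchelated methyl ethers to the triphenol 2-[(1R)-1-{(1R,2R)-2-[(1R,3R)-2,2-dimethyl-3-(3-oxobutyl)cyclopropyl]-1-methyl-3-oxocyclopentyl}-3-methylbutyl]benzene-1,3,5-triol F4. Vilsmeier–Haack formylation of this phloroglucinol (POCl3, DMF, 0 °C → rt, then aqueous hydrolysis) installs both formyl groups and rejoins the route at the target 20.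

Step 10. Slow C–O coupling of the hindered, trisubstituted allylic alcohol leaves time for reduction of the alkenyl iodide and for base-induced aldol reactions of the methyl ketone. The fallback is a copper-free Horner–Wittig enol-ether synthesis. Setting out from 15, O-alkylation with (diphenylphosphoryl)methyl 4-methylbenzenesulfonate (NaH, THF) gives the phosphine oxide ({[(2E,4R)-3,6-dimethyl-4-(2,4,6-trimethoxyphenyl)hept-2-en-1-yl]oxy}methyl)(diphenyl)phosphane oxide F5. Its lithium derivative (LiN(i-Pr)2, THF, −78 °C) adds to the aldehyde group of 3 to give the β-hydroxy phosphine oxide adduct F6. The diastereomer that leads to the (E)-enol ether is separated and eliminated stereospecifically (NaH, DMF), rejoining the route at 16.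

**Further compounds**

F1 | step 11 | (2E,4R)-3,6-dimethyl-4-(2,4,6-trimethoxyphenyl)hept-2-en-1-yl 2-[(1S,3R)-2,2-dimethyl-3-(3-oxobutyl)cyclopropyl]acetate | `CC(=O)CC[C@@H]1[C@H](CC(=O)OC/C=C(\C)[C@@H](CC(C)C)c2c(OC)cc(OC)cc2OC)C1(C)C`
F2 | step 11 | (2R,3R,4R)-2-[(1R,3R)-2,2-dimethyl-3-(3-oxobutyl)cyclopropyl]-3-ethenyl-3,6-dimethyl-4-(2,4,6-trimethoxyphenyl)heptanoic acid | `CC(=O)CC[C@@H]1[C@H]([C@@H](C(=O)O)[C@](C)(C=C)[C@@H](CC(C)C)c2c(OC)cc(OC)cc2OC)C1(C)C`
F3 | step 11 | (2R,3R,4R)-3-ethenyl-2-[(1R,3R)-3-(3-hydroxybutyl)-2,2-dimethylcyclopropyl]-3,6-dimethyl-4-(2,4,6-trimethoxyphenyl)heptan-1-ol (secondary carbinol epimers) | `CC(O)CC[C@@H]1[C@H]([C@@H](CO)[C@](C)(C=C)[C@@H](CC(C)C)c2c(OC)cc(OC)cc2OC)C1(C)C`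
F4 | step 13 | 2-[(1R)-1-{(1R,2R)-2-[(1R,3R)-2,2-dimethyl-3-(3-oxobutyl)cyclopropyl]-1-methyl-3-oxocyclopentyl}-3-methylbutyl]benzene-1,3,5-triol | `CC(=O)CC[C@@H]1[C@H]([C@H]2C(=O)CC[C@]2(C)[C@@H](CC(C)C)c2c(O)cc(O)cc2O)C1(C)C`
F5 | step 10 | ({[(2E,4R)-3,6-dimethyl-4-(2,4,6-trimethoxyphenyl)hept-2-en-1-yl]oxy}methyl)(diphenyl)phosphane oxide | `O=P(COC/C=C(\C)[C@@H](CC(C)C)c1c(OC)cc(OC)cc1OC)(c1ccccc1)c1ccccc1`
F6 | step 10 | β-hydroxy phosphine oxide adduct of F5 and 3 (carbinol and phosphorus-bearing centres undefined) | `CC(=O)CC[C@@H]1[C@H](C(O)C(OC/C=C(\C)[C@@H](CC(C)C)c2c(OC)cc(OC)cc2OC)P(=O)(c2ccccc2)c2ccccc2)C1(C)C`
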